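**Remarks on the chemistry (assumptions)**

- Atom labels C1–C10 are those of the hydroazulene core of the target (C1 methyl-bearing fusion carbon, C2/C3 CH2, C4 isopropyl carbinol, C5 fusion CH, C6 aroyloxy carbon, C7=C8 with methyl on C8, C9 acetoxy carbon, C10 CH2). They are used for every intermediate. TBS = tert-butyldimethylsilyl.
- Compounds 7 and 28 are assumed to be catalogue compounds. Where a name and a SMILES string could be read differently, the SMILES string is meant.
- The planned key-step precursor, its product, L-valine and the three alternative products were checked against the target. Their configurations at C1, C4 and C5 are mutually consistent (retention at C4 in both the diazotisation and the insertion), so no stereostructure needed correction.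
- One point of design was corrected. A 2,2-dimethoxyethyl arm on C1 would place an acetal oxygen five atoms from the carbene carbon, where five-membered oxonium-ylide formation and 1,2-shift compete with C–H insertion. The C10–C9 arm is therefore carried as a 2-(silyloxy)ethyl group; the carbon skeleton of precursor and product is unchanged.
- The glutaconate/esterase route to the quaternary centre was also replaced. C1 is set by a catalytic asymmetric conjugate methylation of a cyclopentenone, whose ring is then cut between C6 and C9.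

**Structural features**

The target is a daucane: a cyclopentane (C1–C5) trans-fused through the C1–C5 bond to a cycloheptene (C1, C5–C10) whose only double bond, C7=C8, carries a methyl group on C8. Four of the five stereocentres are contiguous: the methyl-bearing quaternary C1, the fusion methine C5, the fully substituted carbinol C4 (hydroxyl and isopropyl) and the aroyloxy carbon C6. The fifth, the acetoxy carbon C9, lies across the alkene from C6 and is insulated from the others by C10. The C1 methyl and the C4 hydroxyl are on one face; H5, the C6 oxygen and the C9 oxygen are on the other. C6 therefore leaves C5 on the face of the C4 oxygen, and C10 leaves C1 on the opposite face. The fragile parts are the two allylic esters flanking the alkene (ionisation, acyl transfer, hydrolysis), the free phenol and, at the aldehyde level of C6, the β-oxygen on C4 (elimination, retro-aldol). The real difficulty is the congested C1–C5–C4 triad, in which C5 sits between two fully substituted carbons and must carry C6 trans to the C1 arm, together with the remote C9 centre. The key step uses the fact that C4 carries oxygen, isopropyl and a bond to C5. With that bond replaced by hydrogen, C4 is the α-carbon of the hydroxy acid from L-valine. Its C–H is oxygen-activated and 1,5 to C5, and the quaternary C1 offers a carbene at C5 no hydrogen to migrate.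

**Logic of the disconnections**

34 ⇒ 33 ⇒ 32: only bonds to oxygen are cut (two O–Si bonds, then the C9 O-acetyl bond). This hides the phenol and the C4 hydroxyl under one silyl type and leaves the C9 oxygen as the single free hydroxyl. The demand on the forward steps is an acetylation that meets only one hydroxyl and a desilylation that spares two allylic esters.

32 ⇒ 31: the C8–C9 bond is cut. C9 is a carbinol next to an alkene carbon, so it can arise from an alkenyl metal at C8 and an aldehyde at C9. The cut removes the seven-membered ring and the C9 stereocentre. It demands a Z vinyl iodide with iodine cis to C6, a metal that tolerates two esters, and facial control at C9 by the closing ring.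

31 ⇒ 30 ⇒ 29 ⇒ 27 + 28: the C9 oxidation level and its silyl ether are adjusted, then the C6 O-acyl bond is cut. Acylating C6 before C9 is unmasked means the two carbinols never compete for an acyl group. The aromatic part leaves as 28. The forward steps must acylate a hindered alcohol and cleave a primary silyl ether in the presence of a tertiary and an aryl silyl ether.

27 ⇒ 25 ⇒ 24 ⇒ 23 ⇒ 21 + 22: the C8–iodine and C7–H bonds are traced to an alkyne, the C6–H bond to a ketone, and the C6–C7 bond is cut. A propargylic alcohol gives the Z iodide with full regio- and stereocontrol. C6 is set by a reagent-controlled ketone reduction because C5, flanked by two fully substituted carbons, gives no dependable facial bias. The three-carbon unit leaves as 22. The demand is a reduction catalyst that treats the alkynyl group as the small substituent.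

21 ⇒ 20 ⇒ 19 ⇒ 18: after adjusting the oxidation level of C6, the C4–C5 bond is cut. This is the strategic cut: it opens the cyclopentane, removes the C5 stereocentre and turns the tertiary carbinol C4 into an ordinary secondary, chiral-pool carbinol. The forward step must insert at C4–H only, with retention, and must place the ester trans to the C1 arm. 18 is kept acyclic so that the ester is free to take that position, and its arm oxygen is a silyl ether.

18 ⇒ 17 ⇒ 16: the C5=N2 bond and the temporary C5–benzoyl bond are cut. An unactivated ester does not accept a diazo group directly; a removable acyl group solves this. The demand is enolisation of a neopentyl-type methylene.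

16 ⇒ 13 ⇒ 11 ⇒ 10: the two two-carbon arms on C1 differ only in the oxidation level of their ends, so C6 and C9 are reconnected into a ring. The acyclic quaternary centre becomes the β-carbon of a cyclopentanone, a class accessible by catalytic asymmetric conjugate addition. The forward sequence must enolise regioselectively away from the quaternary carbon and keep the arms differentiated after cleavage.

10 ⇒ 9: the C1–CH3 bond is cut. The catalyst distinguishes the two faces of an enone, not two similar alkyl groups, which is the easier task. The demand is methyl delivery to the Si face of the β-carbon.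

9 ⇒ 6 + 7: the C1–C2 bond is cut as an sp2–sp3 cross-coupling. This separates the five-carbon ring piece from the valine-derived chain and demands clean anti-Markovnikov hydroboration of 6.

6 ⇒ 4 ⇒ 3 ⇒ 2 ⇒ 1: the C2=C3 bond (olefination), the O–Si and O–CH3 bonds and finally C–O for C–N are traced back. C4 comes from the chiral pool; every forward step must leave it untouched or proceed with retention.

**Other disconnections considered**

Alternative 1:
- Cut: the C1–CH3 and C5–C6 bonds, leaving a cyclopentenone whose carbonyl carbon is the future C4.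
- Forward key step: Cu(OTf)2 with a chiral N-heterocyclic carbene would add Me3Al to the β-carbon of the enone A1. The aluminium enolate would be captured at C5 by the iodo-enal A2 to give the aldol A3.
- In its favour: two C–C bonds and three stereocentres (C1, C5, C6) in one flask, C1 by catalyst control, and the complete C6–C8 vinyl iodide delivered ready for the C8–C9 closure.
- Against it here:
  - C4 remains a ketone. Isopropyl and the tertiary hydroxyl would have to come from addition of a bulky, basic nucleophile to a hindered, enolisable cyclopentanone that is also a β-hydroxy ketone, so enolisation, reduction and retro-aldol cleavage of C5–C6 compete. The C4 configuration would rest on substrate control alone.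
  - The enolate face that A2 must choose is differentiated only by methyl against allyl on C1.
  - The allyl arm must be cut back by one carbon to the C9 aldehyde beside the vinyl iodide.
- Comparison:
  - Structure: A3 holds C1, C5, C6 and C7–C8 but not C4; 19 holds C1, C4 and C5 but not C6–C8.
  - Mechanism: the chosen plan fixes C4 by a stereospecific, retentive insertion on a chiral-pool centre. Alternative 1 would fix it by a diastereoselective carbonyl addition at the most crowded carbon, which is the weaker guarantee.
  - Step economy: Alternative 1 is clearly the better plan. A3 lies two or three steps from simple materials, whereas 19 needs twelve. It is also better in creating C6 without an oxidation–reduction detour.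
  - In the way C1 is set the two plans are equal, since step 6 uses the same class of conjugate methylation.

Alternative 2:
- Cut: the C6–C7 bond of the cycloheptene.
- Forward key step: CrCl2 with catalytic NiCl2 would convert the terminal Z vinyl iodide of the aldehyde A4 into an alkenylchromium species at C7. This adds to the C6 aldehyde on C5 and gives the ring alcohol A5.
- In its favour: it is the same reaction class as step 22. The C9 acetoxy centre is in place before closure and could be set on an unhindered open-chain aldehyde under reagent control. On C9 this is better than the chosen plan, where C9 depends on the conformation of the closing ring. The nucleophilic carbon C7 carries hydrogen and is less hindered than C8.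
- Against it here:
  - The electrophile becomes the C6 aldehyde wedged between two fully substituted carbons, so addition would be slow relative to protodemetalation and oligomerisation.
  - C6, which the chosen plan sets by reagent control, would be the centre left to ring conformation.
  - The hindered C6 hydroxyl of A5 would still have to be aroylated after closure.
  - Placing iodine on the terminal carbon cis to C9 needs an anti carbometalation of a propargylic alcohol, not the simple hydroxyl-directed hydroalumination of step 18.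
- Comparison: ring, bond type and mechanism are the same, and the alternative is compatible with the same cyclopentane construction through 19. It is a variant of the endgame with about equal step count. It exchanges which carbinol is left to substrate control, and C6 is the more crowded one to leave.

Alternative 3:
- Cut: C8 is excised, tracing the cycloheptene to a six-membered ring with a C7=C9 double bond in a trans-hydrindene; C8 returns as a dibromocarbene unit.
- Forward key step: AgOAc in acetic acid would abstract bromide from the dibromocyclopropane A6. Disrotatory opening of the C7–C9 bond gives a 2-bromoallyl cation across C7–C8–C9 in a seven-membered ring, and acetate captures C9 to give A7.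
- In its favour: the ring arises by expansion of a six-membered ring, with no medium-ring closure from an open chain, no high dilution and no stoichiometric chromium. The C9 acetate is installed in the same step. On the ring-forming event and on handling it is the better plan.
- Against it here:
  - The cation can be captured at C7 or C9 and from either face. Regiochemistry rests only on the inductive effect of the C6 oxygen and facial selectivity on the shape of a flexible cation.
  - The C8 bromine must still be exchanged for methyl next to an allylic acetate, which zerovalent palladium can ionise and methylcuprates can displace.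
  - A hydrindene carrying C1, C4, C5 and C6 correctly is no easier to reach than 19.
- Comparison: structurally it defers the C8 methyl and puts C9 at risk. Mechanistically it is a cationic process with less built-in stereocontrol than the organochromium addition. In step count it would at best equal the chosen plan, since the saved acetylation is paid back by the methylation.

Key step: step 12

**Route**

Step 1
Reactants: 1 L-valine
Product: 2 (S)-2-hydroxy-3-methylbutanoic acid
Conditions: NaNO2, H2SO4 (1 M aq.), 0 → 25 °C
Reagents that add atoms: water, O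
Why: Diazotisation of the α-amino acid; the carboxylate displaces N2 to an α-lactone that water reopens, so two inversions give net retention and the (S) carbinol that becomes C4.

Step 2
Reactants: 2 (S)-2-hydroxy-3-methylbutanoic acid
Product: 3 methyl (S)-2-hydroxy-3-methylbutanoate
Conditions: MeOH, H2SO4 (cat.), reflux
Reagents that add atoms: methanol, CO
Why: Fischer esterification; the stereocentre is not involved.

Step 3
Reactants: 3 methyl (S)-2-hydroxy-3-methylbutanoate
Product: 4 methyl (S)-2-(TBS-oxy)-3-methylbutanoate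
Conditions: TBSCl, imidazole, DMF, 25 °C
Reagents that add atoms: tert-butyldimethylsilyl chloride, CC(C)(C)[Si](C)(C)Cl
Why: Silylation of the secondary alcohol; the silyl ether is the oxygen substituent that later activates the C4–H bond and is not a chelating or strongly donating group.

Step 4
Reactants: 4 methyl (S)-2-(TBS-oxy)-3-methylbutanoate
Product: 6 (S)-3-(TBS-oxy)-4-methylpent-1-ene, via aldehyde 5 (not isolated)
Conditions: iBu2AlH, CH2Cl2, −78 °C; then Ph3P=CH2 (from Ph3PCH3Br, KN(SiMe3)2), THF, −78 → 25 °C
Reagents that add atoms: methyltriphenylphosphonium bromide, [Br-].C[P+](c1ccccc1)(c1ccccc1)c1ccccc1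
Why: Partial reduction stops at the aluminium hemiacetal, which releases 5 in the presence of the ylide; Wittig methylenation then gives the terminal alkene without isolating the epimerisable α-silyloxy aldehyde.

Step 5
Reactants: 6 (S)-3-(TBS-oxy)-4-methylpent-1-ene; 7 3-bromocyclopent-2-en-1-one
Product: 9 3-[(R)-3-(TBS-oxy)-4-methylpentyl]cyclopent-2-en-1-one, via alkylborane 8 (not isolated)
Conditions: 9-BBN, THF, 25 °C; then 7, PdCl2(dppf) (3 mol %), K3PO4 (aq.), DMF, 50 °C
Reagents that add atoms: none
Why: Anti-Markovnikov hydroboration places boron on the terminal carbon, and B-alkyl Suzuki–Miyaura coupling with the vinylogous acyl bromide forms the C1–C2 bond; C4 is untouched (its descriptor changes only by priority).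

Step 6
Reactants: 9 3-[(R)-3-(TBS-oxy)-4-methylpentyl]cyclopent-2-en-1-one
Product: 10 (R)-3-methyl-3-[(R)-3-(TBS-oxy)-4-methylpentyl]cyclopentan-1-one
Conditions: Me3Al, Cu(OTf)2 (5 mol %), chiral sulfonate-bearing N-heterocyclic carbene ligand (5 mol %), THF, −78 °C; aq. NH4Cl
Reagents that add atoms: trimethylaluminium, C[Al](C)C
Why: Copper-catalysed asymmetric conjugate addition of a methylaluminium reagent to a β-alkylcyclopentenone, a known route to all-carbon quaternary centres; the ligand antipode that delivers methyl to the Si face of the β-carbon sets C1 as (R) by catalyst control. Any C1 epimer is a diastereomer (C4 is fixed) and can be removed after ring formation in step 12.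

Step 7
Reactants: 10 (R)-3-methyl-3-[(R)-3-(TBS-oxy)-4-methylpentyl]cyclopentan-1-one
Product: 11 (R)-4-methyl-4-[(R)-3-(TBS-oxy)-4-methylpentyl]-1-(trimethylsilyloxy)cyclopent-1-ene
Conditions: LiN(iPr)2, Me3SiCl, THF, −78 °C
Reagents that add atoms: chlorotrimethylsilane, C[Si](C)(C)Cl
Why: Kinetic deprotonation with in situ silylation takes the α-methylene remote from the quaternary carbon (the other is neopentyl-like), which decides that the enol double bond lies between C6 and C9.

Step 8
Reactants: 11 (R)-4-methyl-4-[(R)-3-(TBS-oxy)-4-methylpentyl]-1-(trimethylsilyloxy)cyclopent-1-ene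
Product: 13 (R)-4-methyl-4-[(R)-3-(TBS-oxy)-4-methylpentyl]oxan-2-one, via hydroxy acid 12 (not isolated)
Conditions: O3, CH2Cl2/MeOH, −78 °C; NaBH4, −78 → 25 °C; then 1 M HCl to pH 3, 25 °C
Reagents that add atoms: ozone, [O-][O+]=O
Why: Ozonolysis of the silyl enol ether cleaves the C6–C9 bond to a silyl ester at C6 and an aldehyde at C9; borohydride reduces the peroxide and the aldehyde, and acidification closes 12 to the δ-lactone, so the two arms on C1 leave the step differentiated. No stereocentre is touched.

Step 9
Reactants: 13 (R)-4-methyl-4-[(R)-3-(TBS-oxy)-4-methylpentyl]oxan-2-one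
Product: 16 methyl (3R,6R)-6-(TBS-oxy)-3-[2-(TBS-oxy)ethyl]-3,7-dimethyloctanoate, via potassium carboxylate 14 (not isolated), via hydroxy ester 15 (not isolated)
Conditions: KOH, MeOH/H2O, 25 °C; evaporation; MeI, DMF, 0 → 25 °C; then TBSCl, imidazole, 25 °C
Reagents that add atoms: potassium hydroxide, [K+].[OH-]; iodomethane, CI; tert-butyldimethylsilyl chloride, CC(C)(C)[Si](C)(C)Cl
Why: Saponification gives the potassium 5-hydroxy carboxylate, which iodomethane alkylates at the carboxylate only; silylation in the same flask traps the hydroxy ester before it can relactonise. The arm oxygen is deliberately carried as a hindered silyl ether, a poor donor towards a carbene.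

Step 10
Reactants: 16 methyl (3R,6R)-6-(TBS-oxy)-3-[2-(TBS-oxy)ethyl]-3,7-dimethyloctanoate
Product: 17 methyl (3R,6R)-2-benzoyl-6-(TBS-oxy)-3-[2-(TBS-oxy)ethyl]-3,7-dimethyloctanoate (both C2 epimers)
Conditions: NaH, PhCO2Me, DME, reflux; AcOH quench
Reagents that add atoms: methyl benzoate, COC(=O)c1ccccc1
Why: Crossed Claisen condensation with a non-enolisable ester, driven by deprotonation of the β-keto ester product; it activates C5 for diazo transfer. The new centre at C5 is irrelevant because it becomes trigonal in step 11.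

Step 11
Reactants: 17 methyl (3R,6R)-2-benzoyl-6-(TBS-oxy)-3-[2-(TBS-oxy)ethyl]-3,7-dimethyloctanoate
Product: 18 methyl (3R,6R)-2-diazo-6-(TBS-oxy)-3-[2-(TBS-oxy)ethyl]-3,7-dimethyloctanoate
Conditions: 4-nitrobenzenesulfonyl azide, DBU, CH2Cl2, 0 °C
Reagents that add atoms: 4-nitrobenzenesulfonyl azide, [N-]=[N+]=NS(=O)(=O)c1ccc(cc1)[N+](=O)[O-]
Why: Deacylative (Regitz-type) diazo transfer: the enolate attacks the sulfonyl azide and the adduct fragments with loss of the benzoyl group as the N-sulfonylbenzamide, leaving the α-diazo ester.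

Step 12
Reactants: 18 methyl (3R,6R)-2-diazo-6-(TBS-oxy)-3-[2-(TBS-oxy)ethyl]-3,7-dimethyloctanoate
Product: 19 methyl (1R,2R,5R)-2-(TBS-oxy)-5-[2-(TBS-oxy)ethyl]-5-methyl-2-(propan-2-yl)cyclopentane-1-carboxylate (ester cis to the silyloxy group and to the methyl group)
Conditions: Rh2(OAc)4 (1 mol %), CH2Cl2, 25 °C, slow addition of 18
Reagents that add atoms: none
Why: Rh2(OAc)4 takes up the diazo carbon of 18 and loses N2 to give an electrophilic dirhodium carbene at C5, which inserts into the C4–H bond through a concerted three-centre (C5, H, C4) transition state; the closest known reaction type is the dirhodium-catalysed intramolecular 1,5 C–H insertion of α-diazo esters into ether-activated methine C–H bonds. The cyclopentane C1–C2–C3–C4–C5 closes by 1,5-insertion through a chair-like arrangement in which the C4–C5 bond is the only bond made. C4 is controlled by the mechanism: the carbene engages the C–H bond from the side of the hydrogen, so the valine-derived configuration is retained and the oxygen ends on the face of the C1 methyl group. C5 is controlled by the substrate: in the transition state the ester turns away from the isopropyl group on C4 and from the silyloxyethyl arm on C1, which places it cis to the C4 oxygen and trans to the arm, the relationship that later becomes the trans ring fusion. The step needs site selectivity for C4–H; this is secured by the preference for five-membered ring formation, by activation of this bond by the adjacent silyloxy oxygen, by the quaternary C1 (no β-hydrogen for a 1,2-shift, and a gem-dialkyl effect) and by the absence of any alkene. The arm oxygen sits where a five-membered oxonium ylide could form, which is why it is a hindered silyl ether and not an acetal; the isopropyl methine is one atom further away and not oxygen-activated.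

Step 13
Reactants: 19 methyl (1R,2R,5R)-2-(TBS-oxy)-5-[2-(TBS-oxy)ethyl]-5-methyl-2-(propan-2-yl)cyclopentane-1-carboxylate
Product: 20 [(1S,2R,5R)-2-(TBS-oxy)-5-[2-(TBS-oxy)ethyl]-5-methyl-2-(propan-2-yl)cyclopentyl]methanol
Conditions: LiAlH4, Et2O, 0 → 25 °C
Reagents that add atoms: none
Why: Hydride reduction of the hindered ester to the primary alcohol; silyl ethers are inert and no stereocentre changes (the C5 descriptor changes by priority only).

Step 14
Reactants: 20 [(1S,2R,5R)-2-(TBS-oxy)-5-[2-(TBS-oxy)ethyl]-5-methyl-2-(propan-2-yl)cyclopentyl]methanol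
Product: 21 (1R,2R,5R)-2-(TBS-oxy)-5-[2-(TBS-oxy)ethyl]-5-methyl-2-(propan-2-yl)cyclopentane-1-carbaldehyde
Conditions: Dess–Martin periodinane, pyridine, CH2Cl2, 25 °C
Reagents that add atoms: none
Why: Dess–Martin oxidation under buffered, non-basic conditions gives the C6 aldehyde without epimerisation at C5 or β-elimination of the C4 silyloxy group.

Step 15
Reactants: 21 (1R,2R,5R)-2-(TBS-oxy)-5-[2-(TBS-oxy)ethyl]-5-methyl-2-(propan-2-yl)cyclopentane-1-carbaldehyde; 22 prop-1-ynylmagnesium bromide
Product: 23 1-[(1S,2R,5R)-2-(TBS-oxy)-5-[2-(TBS-oxy)ethyl]-5-methyl-2-(propan-2-yl)cyclopentyl]but-2-yn-1-ol (both C6 epimers)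
Conditions: THF, −78 → 0 °C; aq. NH4Cl
Reagents that add atoms: none
Why: Grignard addition forms the C6–C7 bond; because C5 lies between two fully substituted carbons no dependable facial bias is expected, so both C6 epimers are carried on and converged in steps 16 and 17.

Step 16
Reactants: 23 1-[(1S,2R,5R)-2-(TBS-oxy)-5-[2-(TBS-oxy)ethyl]-5-methyl-2-(propan-2-yl)cyclopentyl]but-2-yn-1-ol
Product: 24 1-[(1R,2R,5R)-2-(TBS-oxy)-5-[2-(TBS-oxy)ethyl]-5-methyl-2-(propan-2-yl)cyclopentyl]but-2-yn-1-one
Conditions: Dess–Martin periodinane, pyridine, CH2Cl2, 25 °C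
Reagents that add atoms: none
Why: Dess–Martin oxidation of both propargylic epimers to one ynone erases the unselective C6 centre.

Step 17
Reactants: 24 1-[(1R,2R,5R)-2-(TBS-oxy)-5-[2-(TBS-oxy)ethyl]-5-methyl-2-(propan-2-yl)cyclopentyl]but-2-yn-1-one
Product: 25 (R)-1-[(1S,2R,5R)-2-(TBS-oxy)-5-[2-(TBS-oxy)ethyl]-5-methyl-2-(propan-2-yl)cyclopentyl]but-2-yn-1-ol
Conditions: (R)-2-methyl-CBS-oxazaborolidine (0.5 equiv), catecholborane, toluene, −78 °C
Reagents that add atoms: none
Why: Corey–Bakshi–Shibata reduction: the ketone binds to the oxazaborolidine–borane complex with the slim propynyl group as the small and the ring carbon as the large substituent, so hydride reaches one face and C6 is set by reagent control with the spatial arrangement of the target (R here, S once the seven-membered ring is closed).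

Step 18
Reactants: 25 (R)-1-[(1S,2R,5R)-2-(TBS-oxy)-5-[2-(TBS-oxy)ethyl]-5-methyl-2-(propan-2-yl)cyclopentyl]but-2-yn-1-ol
Product: 27 (R,Z)-3-iodo-1-[(1S,2R,5R)-2-(TBS-oxy)-5-[2-(TBS-oxy)ethyl]-5-methyl-2-(propan-2-yl)cyclopentyl]but-2-en-1-ol, via alkenylalanate 26 (not isolated)
Conditions: NaAlH2(OCH2CH2OCH3)2, THF, 0 → 25 °C; then I2, THF, −78 → 0 °C
Reagents that add atoms: iodine, II
Why: Hydroxyl-directed trans-hydroalumination: the alkoxy-aluminium hydride delivers hydride to C7 and aluminium to C8 within the five-membered aluminate 26, and iodine replaces the carbon–aluminium bond with retention, giving the Z iodide with iodine cis to C6 as the ring requires.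

Step 19
Reactants: 27 (R,Z)-3-iodo-1-[(1S,2R,5R)-2-(TBS-oxy)-5-[2-(TBS-oxy)ethyl]-5-methyl-2-(propan-2-yl)cyclopentyl]but-2-en-1-ol; 28 4-(TBS-oxy)benzoic acid
Product: 29 (R,Z)-3-iodo-1-[(1S,2R,5R)-2-(TBS-oxy)-5-[2-(TBS-oxy)ethyl]-5-methyl-2-(propan-2-yl)cyclopentyl]but-2-enyl 4-(TBS-oxy)benzoate
Conditions: DCC, DMAP, CH2Cl2, 25 → 40 °C
Reagents that add atoms: none
Why: Steglich esterification (carbodiimide activation, acyl transfer through DMAP) of the only free hydroxyl; the phenol of the acid is masked so that it cannot compete.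

Step 20
Reactants: 29 (R,Z)-3-iodo-1-[(1S,2R,5R)-2-(TBS-oxy)-5-[2-(TBS-oxy)ethyl]-5-methyl-2-(propan-2-yl)cyclopentyl]but-2-enyl 4-(TBS-oxy)benzoate
Product: 30 (R,Z)-1-[(1S,2R,5R)-2-(TBS-oxy)-5-(2-hydroxyethyl)-5-methyl-2-(propan-2-yl)cyclopentyl]-3-iodobut-2-enyl 4-(TBS-oxy)benzoate
Conditions: camphorsulfonic acid (10 mol %), MeOH/CH2Cl2, 0 °C
Reagents that add atoms: none
Why: Acid-catalysed methanolysis removes the primary alkyl silyl ether much faster than the tertiary alkyl and the aryl silyl ethers, which are shielded sterically and electronically from protonation-assisted cleavage.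

Step 21
Reactants: 30 (R,Z)-1-[(1S,2R,5R)-2-(TBS-oxy)-5-(2-hydroxyethyl)-5-methyl-2-(propan-2-yl)cyclopentyl]-3-iodobut-2-enyl 4-(TBS-oxy)benzoate
Product: 31 (R,Z)-1-[(1S,2R,5R)-2-(TBS-oxy)-5-methyl-5-(2-oxoethyl)-2-(propan-2-yl)cyclopentyl]-3-iodobut-2-enyl 4-(TBS-oxy)benzoate
Conditions: Dess–Martin periodinane, pyridine, CH2Cl2, 25 °C
Reagents that add atoms: none
Why: Dess–Martin oxidation of the primary alcohol to the C9 aldehyde under neutral conditions that leave the vinyl iodide, the ester and the silyl ethers alone.

Step 22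
Reactants: 31 (R,Z)-1-[(1S,2R,5R)-2-(TBS-oxy)-5-methyl-5-(2-oxoethyl)-2-(propan-2-yl)cyclopentyl]-3-iodobut-2-enyl 4-(TBS-oxy)benzoate
Product: 32 (1R,4R,5S,6S,9S)-4-(TBS-oxy)-9-hydroxydauc-7-en-6-yl 4-(TBS-oxy)benzoate
Conditions: CrCl2 (8 equiv), NiCl2 (2 mol %), DMF, 25 °C, high dilution
Reagents that add atoms: none
Why: Nozaki–Hiyama–Kishi reaction: zerovalent nickel inserts into the carbon–iodine bond at C8, the alkenyl group passes to trivalent chromium with retention of the Z geometry and adds to the C9 aldehyde, closing the seven-membered ring while both esters are tolerated. In the chair-like cycloheptene transition state the aldehyde oxygen should sit pseudo-equatorial on the face opposite the C1 methyl group to avoid a 1,3-diaxial contact, which gives the 9α alcohol, cis to the C6 oxygen.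

Step 23
Reactants: 32 (1R,4R,5S,6S,9S)-4-(TBS-oxy)-9-hydroxydauc-7-en-6-yl 4-(TBS-oxy)benzoate
Product: 33 (1R,4R,5S,6S,9S)-9-acetoxy-4-(TBS-oxy)dauc-7-en-6-yl 4-(TBS-oxy)benzoate
Conditions: Ac2O, pyridine, DMAP (cat.), CH2Cl2, 0 → 25 °C
Reagents that add atoms: acetic anhydride, CC(=O)OC(C)=O
Why: Acetylation of the single free hydroxyl; no other nucleophilic group is present.

Step 24
Reactants: 33 (1R,4R,5S,6S,9S)-9-acetoxy-4-(TBS-oxy)dauc-7-en-6-yl 4-(TBS-oxy)benzoate
Product: 34 (1R,4R,5S,6S,9S)-9-acetoxy-4-hydroxydauc-7-en-6-yl 4-hydroxybenzoate (target)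
Conditions: HF·pyridine, pyridine, THF, 0 → 40 °C
Reagents that add atoms: none
Why: Fluoride cleaves the aryl silyl ether quickly and the tertiary silyl ether more slowly under mildly acidic conditions that should neither hydrolyse nor migrate the two esters, releasing the phenol and the C4 hydroxyl.

**Compound list**

1 | L-valine, (S)-2-amino-3-methylbutanoic acid | N[C@@H](C(C)C)C(=O)O | starting material
2 | (S)-2-hydroxy-3-methylbutanoic acid | CC(C)[C@H](O)C(=O)O | intermediate
3 | methyl (S)-2-hydroxy-3-methylbutanoate | CC(C)[C@H](O)C(=O)OC | intermediate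
4 | methyl (S)-2-(TBS-oxy)-3-methylbutanoate | CC(C)[C@H](O[Si](C)(C)C(C)(C)C)C(=O)OC | intermediate
5 | (S)-2-(TBS-oxy)-3-methylbutanal | CC(C)[C@H](O[Si](C)(C)C(C)(C)C)C=O | intermediate
6 | (S)-3-(TBS-oxy)-4-methylpent-1-ene | CC(C)[C@H](O[Si](C)(C)C(C)(C)C)C=C | intermediate
7 | 3-bromocyclopent-2-en-1-one | O=C1CCC(Br)=C1 | starting material
8 | 9-[(R)-3-(TBS-oxy)-4-methylpentyl]-9-borabicyclo[3.3.1]nonane | CC(C)[C@H](O[Si](C)(C)C(C)(C)C)CCB1C2CCCC1CCC2 | intermediate
9 | 3-[(R)-3-(TBS-oxy)-4-methylpentyl]cyclopent-2-en-1-one | O=C1C=C(CC[C@@H](O[Si](C)(C)C(C)(C)C)C(C)C)CC1 | intermediate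
10 | (R)-3-methyl-3-[(R)-3-(TBS-oxy)-4-methylpentyl]cyclopentan-1-one | C[C@@]1(CC[C@@H](O[Si](C)(C)C(C)(C)C)C(C)C)CCC(=O)C1 | intermediate
11 | (R)-4-methyl-4-[(R)-3-(TBS-oxy)-4-methylpentyl]-1-(trimethylsilyloxy)cyclopent-1-ene | C[C@@]1(CC[C@@H](O[Si](C)(C)C(C)(C)C)C(C)C)CC=C(O[Si](C)(C)C)C1 | intermediate
12 | (R)-5-hydroxy-3-methyl-3-[(R)-3-(TBS-oxy)-4-methylpentyl]pentanoic acid | OC(=O)C[C@@](C)(CCO)CC[C@@H](O[Si](C)(C)C(C)(C)C)C(C)C | intermediate
13 | (R)-4-methyl-4-[(R)-3-(TBS-oxy)-4-methylpentyl]oxan-2-one | C[C@@]1(CC[C@@H](O[Si](C)(C)C(C)(C)C)C(C)C)CCOC(=O)C1 | intermediate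
14 | potassium (R)-5-hydroxy-3-methyl-3-[(R)-3-(TBS-oxy)-4-methylpentyl]pentanoate | [K+].[O-]C(=O)C[C@@](C)(CCO)CC[C@@H](O[Si](C)(C)C(C)(C)C)C(C)C | intermediate
15 | methyl (R)-5-hydroxy-3-methyl-3-[(R)-3-(TBS-oxy)-4-methylpentyl]pentanoate | COC(=O)C[C@@](C)(CCO)CC[C@@H](O[Si](C)(C)C(C)(C)C)C(C)C | intermediate
16 | methyl (3R,6R)-6-(TBS-oxy)-3-[2-(TBS-oxy)ethyl]-3,7-dimethyloctanoate | COC(=O)C[C@@](C)(CCO[Si](C)(C)C(C)(C)C)CC[C@@H](O[Si](C)(C)C(C)(C)C)C(C)C | intermediate
17 | methyl (3R,6R)-2-benzoyl-6-(TBS-oxy)-3-[2-(TBS-oxy)ethyl]-3,7-dimethyloctanoate (both C2 epimers) | COC(=O)C(C(=O)c1ccccc1)[C@@](C)(CCO[Si](C)(C)C(C)(C)C)CC[C@@H](O[Si](C)(C)C(C)(C)C)C(C)C | intermediate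
18 | methyl (3R,6R)-2-diazo-6-(TBS-oxy)-3-[2-(TBS-oxy)ethyl]-3,7-dimethyloctanoate | COC(=O)C(=[N+]=[N-])[C@@](C)(CCO[Si](C)(C)C(C)(C)C)CC[C@@H](O[Si](C)(C)C(C)(C)C)C(C)C | intermediate
19 | methyl (1R,2R,5R)-2-(TBS-oxy)-5-[2-(TBS-oxy)ethyl]-5-methyl-2-(propan-2-yl)cyclopentane-1-carboxylate | COC(=O)[C@@H]1[C@@](C)(CCO[Si](C)(C)C(C)(C)C)CC[C@@]1(O[Si](C)(C)C(C)(C)C)C(C)C | intermediate
20 | [(1S,2R,5R)-2-(TBS-oxy)-5-[2-(TBS-oxy)ethyl]-5-methyl-2-(propan-2-yl)cyclopentyl]methanol | OC[C@@H]1[C@@](C)(CCO[Si](C)(C)C(C)(C)C)CC[C@@]1(O[Si](C)(C)C(C)(C)C)C(C)C | intermediate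
21 | (1R,2R,5R)-2-(TBS-oxy)-5-[2-(TBS-oxy)ethyl]-5-methyl-2-(propan-2-yl)cyclopentane-1-carbaldehyde | O=C[C@@H]1[C@@](C)(CCO[Si](C)(C)C(C)(C)C)CC[C@@]1(O[Si](C)(C)C(C)(C)C)C(C)C | intermediate
22 | prop-1-ynylmagnesium bromide | CC#C[Mg]Br | starting material
23 | 1-[(1S,2R,5R)-2-(TBS-oxy)-5-[2-(TBS-oxy)ethyl]-5-methyl-2-(propan-2-yl)cyclopentyl]but-2-yn-1-ol (both carbinol epimers) | CC#CC(O)[C@@H]1[C@@](C)(CCO[Si](C)(C)C(C)(C)C)CC[C@@]1(O[Si](C)(C)C(C)(C)C)C(C)C | intermediate
24 | 1-[(1R,2R,5R)-2-(TBS-oxy)-5-[2-(TBS-oxy)ethyl]-5-methyl-2-(propan-2-yl)cyclopentyl]but-2-yn-1-one | CC#CC(=O)[C@@H]1[C@@](C)(CCO[Si](C)(C)C(C)(C)C)CC[C@@]1(O[Si](C)(C)C(C)(C)C)C(C)C | intermediate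
25 | (R)-1-[(1S,2R,5R)-2-(TBS-oxy)-5-[2-(TBS-oxy)ethyl]-5-methyl-2-(propan-2-yl)cyclopentyl]but-2-yn-1-ol | CC#C[C@H](O)[C@@H]1[C@@](C)(CCO[Si](C)(C)C(C)(C)C)CC[C@@]1(O[Si](C)(C)C(C)(C)C)C(C)C | intermediate
26 | sodium cyclic alkenylalanate: five-membered ring O–Al–C8=C7–C6, aluminium carrying two 2-methoxyethoxy groups | [Na+].CC1=C[C@@H]([C@@H]2[C@@](C)(CCO[Si](C)(C)C(C)(C)C)CC[C@@]2(O[Si](C)(C)C(C)(C)C)C(C)C)O[Al-]1(OCCOC)OCCOC | intermediate
27 | (R,Z)-3-iodo-1-[(1S,2R,5R)-2-(TBS-oxy)-5-[2-(TBS-oxy)ethyl]-5-methyl-2-(propan-2-yl)cyclopentyl]but-2-en-1-ol | C/C(I)=C/[C@H](O)[C@@H]1[C@@](C)(CCO[Si](C)(C)C(C)(C)C)CC[C@@]1(O[Si](C)(C)C(C)(C)C)C(C)C | intermediate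
28 | 4-(TBS-oxy)benzoic acid | OC(=O)c1ccc(O[Si](C)(C)C(C)(C)C)cc1 | starting material
29 | (R,Z)-3-iodo-1-[(1S,2R,5R)-2-(TBS-oxy)-5-[2-(TBS-oxy)ethyl]-5-methyl-2-(propan-2-yl)cyclopentyl]but-2-enyl 4-(TBS-oxy)benzoate | C/C(I)=C/[C@H](OC(=O)c1ccc(O[Si](C)(C)C(C)(C)C)cc1)[C@@H]1[C@@](C)(CCO[Si](C)(C)C(C)(C)C)CC[C@@]1(O[Si](C)(C)C(C)(C)C)C(C)C | intermediate
30 | (R,Z)-1-[(1S,2R,5R)-2-(TBS-oxy)-5-(2-hydroxyethyl)-5-methyl-2-(propan-2-yl)cyclopentyl]-3-iodobut-2-enyl 4-(TBS-oxy)benzoate | C/C(I)=C/[C@H](OC(=O)c1ccc(O[Si](C)(C)C(C)(C)C)cc1)[C@@H]1[C@@](C)(CCO)CC[C@@]1(O[Si](C)(C)C(C)(C)C)C(C)C | intermediate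
31 | (R,Z)-1-[(1S,2R,5R)-2-(TBS-oxy)-5-methyl-5-(2-oxoethyl)-2-(propan-2-yl)cyclopentyl]-3-iodobut-2-enyl 4-(TBS-oxy)benzoate | C/C(I)=C/[C@H](OC(=O)c1ccc(O[Si](C)(C)C(C)(C)C)cc1)[C@@H]1[C@@](C)(CC=O)CC[C@@]1(O[Si](C)(C)C(C)(C)C)C(C)C | intermediate
32 | (1R,4R,5S,6S,9S)-4-(TBS-oxy)-9-hydroxydauc-7-en-6-yl 4-(TBS-oxy)benzoate | O[C@H]1C[C@@]2(C)CC[C@@](O[Si](C)(C)C(C)(C)C)(C(C)C)[C@@H]2[C@@H](OC(=O)c2ccc(O[Si](C)(C)C(C)(C)C)cc2)C=C1C | intermediate
33 | (1R,4R,5S,6S,9S)-9-acetoxy-4-(TBS-oxy)dauc-7-en-6-yl 4-(TBS-oxy)benzoate | CC(=O)O[C@H]1C[C@@]2(C)CC[C@@](O[Si](C)(C)C(C)(C)C)(C(C)C)[C@@H]2[C@@H](OC(=O)c2ccc(O[Si](C)(C)C(C)(C)C)cc2)C=C1C | intermediate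
34 | (1R,4R,5S,6S,9S)-9-acetoxy-4-hydroxydauc-7-en-6-yl 4-hydroxybenzoate | CC(=O)O[C@H]1C[C@@]2(C)CC[C@@](O)(C(C)C)[C@@H]2[C@@H](OC(=O)c2ccc(O)cc2)C=C1C | target

**Step count and risk**

Total step count: 24. Longest linear sequence: 24 steps (1 to 34); 7, 22 and 28 enter as purchased compounds.

Step 12 (key step). The most likely failure is partition of the carbene away from the hindered C4–H bond, which is a methine flanked by isopropyl and a bulky silyloxy group. The carbene could instead attack the silyl ether oxygen of the arm (five-membered oxonium ylide), insert into the isopropyl methine six atoms away, or dimerise. The fallback removes the ether oxygen from the arm; it sets out from 13 and returns at 20. Lactone 13 is opened and methylated as in step 9 but capped with pivaloyl chloride and pyridine, giving methyl (3R,6R)-6-(TBS-oxy)-3,7-dimethyl-3-[2-(pivaloyloxy)ethyl]octanoate F1. An acyloxy oxygen is a far poorer donor than an ether oxygen and deactivates the neighbouring C–H bonds. Benzoylation as in step 10 should give the 2-benzoyl ester F2, diazo transfer as in step 11 the diazo ester F3, and Rh2(OAc)4 the cyclopentane ester F4. LiAlH4 then reduces both esters to the diol F5. Its unhindered C9 hydroxyl is silylated selectively with TBSCl and imidazole at −20 °C (the C6 hydroxymethyl lies between two fully substituted carbons), which rejoins the route at 20.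

Step 10. The most likely failure is incomplete crossed Claisen condensation at the neopentyl-type C5 methylene, together with slow loss of silyl groups to methoxide at reflux. The fallback reaches the diazo ester through the oxidation level of C5; it sets out from 16 and returns at 18, bypassing 17. The potassium enolate of 16 (KN(SiMe3)2, THF, −78 °C) is hydroxylated with 2-(phenylsulfonyl)-3-phenyloxaziridine to the α-hydroxy ester F6. Dess–Martin oxidation gives the α-keto ester F7, and condensation with 4-toluenesulfonohydrazide gives the tosylhydrazone F8. DBU then expels sulfinate (Bamford–Stevens-type elimination) to give 18.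

Step 22. The most likely failure is poor or reversed facial selectivity at C9. Allylic strain between the C8 methyl group and a pseudo-equatorial oxygen works against the 1,3-diaxial argument used above; slow closure with reduction of the carbon–iodine bond is the second concern. The fallback sets out from 31 and returns at 33. If the closure delivers mainly the 9β alcohol, (1R,4R,5S,6S,9R)-4-(TBS-oxy)-9-hydroxydauc-7-en-6-yl 4-(TBS-oxy)benzoate F9, this is not acetylated but inverted. A Mitsunobu reaction (PPh3, diisopropyl azodicarboxylate, acetic acid, THF, 0 → 25 °C) displaces the activated C9 oxygen by acetate with inversion and gives 33 directly.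

Step 24. The most likely failure is incomplete cleavage of the tertiary silyl ether within the time the two allylic esters tolerate fluoride, followed by acyl migration or ester loss on prolonged treatment. The fallback desilylates before the acetate exists; it sets out from 32 and returns at 34. Forcing HF·pyridine (or aqueous HF in MeCN) on 32 gives the triol (1R,4R,5S,6S,9S)-4,9-dihydroxydauc-7-en-6-yl 4-hydroxybenzoate F10. Ac2O and pyridine acetylate the C9 hydroxyl and the phenol (the tertiary C4 hydroxyl is inert) to the diacetate F11. Pyrrolidine in CH2Cl2 at 0 °C then removes only the aryl acetate by aminolysis, giving 34.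

**Further compounds**

F1 | step 12 | methyl (3R,6R)-6-(TBS-oxy)-3,7-dimethyl-3-[2-(pivaloyloxy)ethyl]octanoate | COC(=O)C[C@@](C)(CCOC(=O)C(C)(C)C)CC[C@@H](O[Si](C)(C)C(C)(C)C)C(C)C
F2 | step 12 | methyl (3R,6R)-2-benzoyl-6-(TBS-oxy)-3,7-dimethyl-3-[2-(pivaloyloxy)ethyl]octanoate (both C2 epimers) | COC(=O)C(C(=O)c1ccccc1)[C@@](C)(CCOC(=O)C(C)(C)C)CC[C@@H](O[Si](C)(C)C(C)(C)C)C(C)C
F3 | step 12 | methyl (3R,6R)-2-diazo-6-(TBS-oxy)-3,7-dimethyl-3-[2-(pivaloyloxy)ethyl]octanoate | COC(=O)C(=[N+]=[N-])[C@@](C)(CCOC(=O)C(C)(C)C)CC[C@@H](O[Si](C)(C)C(C)(C)C)C(C)C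
F4 | step 12 | methyl (1R,2R,5R)-2-(TBS-oxy)-5-methyl-5-[2-(pivaloyloxy)ethyl]-2-(propan-2-yl)cyclopentane-1-carboxylate | COC(=O)[C@@H]1[C@@](C)(CCOC(=O)C(C)(C)C)CC[C@@]1(O[Si](C)(C)C(C)(C)C)C(C)C
F5 | step 12 | [(1S,2R,5R)-2-(TBS-oxy)-5-(2-hydroxyethyl)-5-methyl-2-(propan-2-yl)cyclopentyl]methanol | OC[C@@H]1[C@@](C)(CCO)CC[C@@]1(O[Si](C)(C)C(C)(C)C)C(C)C
F6 | step 10 | methyl (3R,6R)-2-hydroxy-6-(TBS-oxy)-3-[2-(TBS-oxy)ethyl]-3,7-dimethyloctanoate (both C2 epimers) | COC(=O)C(O)[C@@](C)(CCO[Si](C)(C)C(C)(C)C)CC[C@@H](O[Si](C)(C)C(C)(C)C)C(C)C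
F7 | step 10 | methyl (3R,6R)-6-(TBS-oxy)-3-[2-(TBS-oxy)ethyl]-3,7-dimethyl-2-oxooctanoate | COC(=O)C(=O)[C@@](C)(CCO[Si](C)(C)C(C)(C)C)CC[C@@H](O[Si](C)(C)C(C)(C)C)C(C)C
F8 | step 10 | methyl (3R,6R)-6-(TBS-oxy)-3-[2-(TBS-oxy)ethyl]-3,7-dimethyl-2-(tosylhydrazono)octanoate | COC(=O)C(=NNS(=O)(=O)c1ccc(C)cc1)[C@@](C)(CCO[Si](C)(C)C(C)(C)C)CC[C@@H](O[Si](C)(C)C(C)(C)C)C(C)C
F9 | step 22 | (1R,4R,5S,6S,9R)-4-(TBS-oxy)-9-hydroxydauc-7-en-6-yl 4-(TBS-oxy)benzoate | O[C@@H]1C[C@@]2(C)CC[C@@](O[Si](C)(C)C(C)(C)C)(C(C)C)[C@@H]2[C@@H](OC(=O)c2ccc(O[Si](C)(C)C(C)(C)C)cc2)C=C1C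
F10 | step 24 | (1R,4R,5S,6S,9S)-4,9-dihydroxydauc-7-en-6-yl 4-hydroxybenzoate | O[C@H]1C[C@@]2(C)CC[C@@](O)(C(C)C)[C@@H]2[C@@H](OC(=O)c2ccc(O)cc2)C=C1C
F11 | step 24 | (1R,4R,5S,6S,9S)-9-acetoxy-4-hydroxydauc-7-en-6-yl 4-acetoxybenzoate | CC(=O)O[C@H]1C[C@@]2(C)CC[C@@](O)(C(C)C)[C@@H]2[C@@H](OC(=O)c2ccc(OC(C)=O)cc2)C=C1C
A1 | alternative 1 | 3-allylcyclopent-2-en-1-one | C=CCC1=CC(=O)CC1
A2 | alternative 1 | (Z)-3-iodobut-2-enal | C/C(I)=C/C=O
A3 | alternative 1 | 3-allyl-3-methyl-2-[(Z)-1-hydroxy-3-iodobut-2-enyl]cyclopentanone with C1, C5 and C6 as in the target | C=CC[C@@]1(C)CCC(=O)[C@@H]1[C@@H](O)/C=C(/C)I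
A4 | alternative 2 | C6 aldehyde on C5 with a C1 arm CH2–CH(OAc)–C(CH3)=CHI (Z, iodine cis to C9), 4-triethylsilyl ether | O=C[C@@H]1[C@@](C)(C[C@H](OC(C)=O)/C(C)=C\I)CC[C@@]1(O[Si](CC)(CC)CC)C(C)C
A5 | alternative 2 | 9-acetoxydauc-7-en-6-ol 4-triethylsilyl ether | CC(=O)O[C@H]1C[C@@]2(C)CC[C@@](O[Si](CC)(CC)CC)(C(C)C)[C@@H]2[C@@H](O)C=C1C
A6 | alternative 3 | dibromocarbene adduct (7,9-cyclopropane on the face of the C1 methyl group, CBr2 = C8) of the 6-(TBS-oxy)-4-(triethylsilyloxy) trans-hydrind-7(9)-ene | BrC1(Br)[C@@H]2C[C@@]3(C)CC[C@@](O[Si](CC)(CC)CC)(C(C)C)[C@@H]3[C@@H](O[Si](C)(C)C(C)(C)C)[C@H]12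
A7 | alternative 3 | 9-acetoxy-8-bromodauc-7-ene 4-triethylsilyl 6-TBS bis-ether | CC(=O)O[C@H]1C[C@@]2(C)CC[C@@](O[Si](CC)(CC)CC)(C(C)C)[C@@H]2[C@@H](O[Si](C)(C)C(C)(C)C)C=C1Br
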